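**Retrosynthetic overview** (ring A numbered C1 OMe, C2 Br, C3 H, C4 OH, C5 OAr, C6 Br; ring B is the 2,4-dibromophenyl ring)

- The target 13 comes from aryl iodide 10 (C4–I to C4–OH), which comes from phenol 8 by para iodination directed by the C1 hydroxyl and then O-methylation at C1.
- The strategy rests on this feature of ring A: the C1 oxygen is flanked by C2–Br and C6–Br, and C5 carries the aryl ether. That is the footprint of a C1 ketone brominated at both alpha carbons with an enol ether at C5.
- Ring A is therefore carried as a cyclohexenone: phenol 8 arises from 3-(2,4-dibromophenoxy)cyclohex-2-en-1-one 4 by threefold bromination and loss of HBr.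
- Enone 4 comes from 3-chlorocyclohex-2-en-1-one 2 and 2,4-dibromophenol 3 by addition–elimination; 2 comes from cyclohexane-1,3-dione 1.
- Ring order: ring B is bought as an arene; ring A is bought as a saturated carbocycle and made aromatic in step 3; no ring is closed.

Key step: step 3

**Step 1**
Reactants: 1 cyclohexane-1,3-dione
Product: 2 3-chlorocyclohex-2-en-1-one
Conditions: (COCl)2 (1.2 equiv), DMF (cat.), CH2Cl2, 0 °C to rt; used crude
Reagents that add atoms: oxalyl chloride, O=C(Cl)C(Cl)=O
Why: The enol of the dione is a vinylogous acid and is converted into the vinylogous acid chloride by Vilsmeier-type activation, with chloride adding to the activated enol carbon and CO, CO2 and HCl leaving.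

**Step 2**
Reactants: 2 3-chlorocyclohex-2-en-1-one; 3 2,4-dibromophenol
Product: 4 3-(2,4-dibromophenoxy)cyclohex-2-en-1-one
Conditions: K2CO3, DMF, 50 °C
Reagents that add atoms: none
Why: Nucleophilic vinylic substitution by addition–elimination: the phenoxide adds to the beta carbon of the beta-chloro enone and chloride is expelled, which forms the C5–O bond without any hindered aryl coupling.

**Step 3**
Reactants: 4 3-(2,4-dibromophenoxy)cyclohex-2-en-1-one; 5 bromine (3.0 equiv)
Product: 8 2,6-dibromo-3-(2,4-dibromophenoxy)phenol, via tribromoenone 6 (not isolated), via dienone tautomer 7 (not isolated)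
Conditions: Br2 (3.0 equiv), NaOAc (3 equiv), AcOH, 5 °C to rt; concentrate; then Li2CO3, LiBr, DMF, 100 °C; dilute HCl work-up
Reagents that add atoms: none
Why: Electrophilic bromination of the vinylogous ester puts the first bromine on the nucleophilic vinylic alpha carbon C6 by addition and loss of HBr; acetate-assisted enolisation toward the only alpha methylene then brings two bromines to C2, the first bromine there acidifying the remaining C2–H so that the third bromine follows to the same carbon, after which no enolisable alpha hydrogen is left and bromination stops. Li2CO3 and LiBr in hot DMF then remove HBr across C2–C3 from tribromide 6, and the cross-conjugated dienone 7 tautomerises to phenol 8. The closest known reaction type is exhaustive alpha-halogenation of cyclohexanones followed by dehydrohalogenation to 2,6-dihalophenols, combined with the classical Li2CO3/LiBr dehydrobromination of alpha-bromo ketones. No ring is closed and no stereocentre is formed; the six-membered carbocycle is kept and only changes oxidation level. The step needs bromination at C6 and C2 but not at the gamma methylene C4, and no aromatisation before the third bromine has arrived: the carbonyl secures the first, because the electron-poor aryloxy group is a weak donor and the protonated enone loses its proton at C2 next to the hydroxy-bearing carbon, and the cold acetate buffer with exactly three equivalents of Br2 secures the second while keeping HBr from cleaving the aryl vinyl ether.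

**Step 4**
Reactants: 8 2,6-dibromo-3-(2,4-dibromophenoxy)phenol
Product: 9 2,6-dibromo-3-(2,4-dibromophenoxy)-4-iodophenol
Conditions: N-iodosuccinimide (1.05 equiv), CF3CO2H (cat.), MeCN, rt
Reagents that add atoms: N-iodosuccinimide, O=C1CCC(=O)N1I
Why: Electrophilic aromatic iodination: both carbons ortho to the hydroxyl carry bromine, so the hydroxyl directs to the para carbon C4, which is also ortho to the aryloxy group, while ring B is deactivated by two bromines.

**Step 5**
Reactants: 9 2,6-dibromo-3-(2,4-dibromophenoxy)-4-iodophenol
Product: 10 1,3-dibromo-4-(2,4-dibromophenoxy)-5-iodo-2-methoxybenzene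
Conditions: MeI, K2CO3, DMF, rt
Reagents that add atoms: iodomethane, CI
Why: Williamson ether synthesis on the only hydroxyl of the molecule; the acidic 2,6-dibromophenol gives its phenoxide readily, so the methyl group is fixed on the C1 oxygen before the C4 oxygen exists.

**Step 6**
Reactants: 10 1,3-dibromo-4-(2,4-dibromophenoxy)-5-iodo-2-methoxybenzene
Product: 13 3,5-dibromo-2-(2,4-dibromophenoxy)-4-methoxyphenol, via arylmagnesium chloride 11 (not isolated), via dimethyl arylboronate 12 (not isolated)
Conditions: iPrMgCl·LiCl (1.05 equiv), THF, −40 °C; B(OMe)3, −40 °C to rt; then H2O2, NaOH aq, 0 °C; dilute HCl work-up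
Reagents that add atoms: hydrogen peroxide, OO (oxygen of the C4 hydroxyl); iPrMgCl, CC(C)[Mg]Cl, and B(OMe)3, COB(OC)OC, add atoms only to intermediates 11 and 12
Why: Iodine–magnesium exchange is much faster than bromine–magnesium exchange at low temperature, so only C4 is metallated; the Grignard carbon has no ortho halogen and cannot form an aryne. Borylation and peroxide oxidation, with aryl migration from boron to oxygen, then turn C4–Mg into C4–OH at the same carbon.

**Compound list**
1 | cyclohexane-1,3-dione | O=C1CCCC(=O)C1 | starting material
2 | 3-chlorocyclohex-2-en-1-one | O=C1CCCC(Cl)=C1 | intermediate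
3 | 2,4-dibromophenol | Oc1ccc(Br)cc1Br | starting material
4 | 3-(2,4-dibromophenoxy)cyclohex-2-en-1-one | O=C1CCCC(Oc2ccc(Br)cc2Br)=C1 | intermediate
5 | bromine | BrBr | starting material
6 | 2,6,6-tribromo-3-(2,4-dibromophenoxy)cyclohex-2-en-1-one | O=C1C(Br)=C(Oc2ccc(Br)cc2Br)CCC1(Br)Br | intermediate
7 | 2,6-dibromo-3-(2,4-dibromophenoxy)cyclohexa-2,5-dien-1-one | O=C1C(Br)=CCC(Oc2ccc(Br)cc2Br)=C1Br | intermediate
8 | 2,6-dibromo-3-(2,4-dibromophenoxy)phenol | Oc1c(Br)ccc(Oc2ccc(Br)cc2Br)c1Br | intermediate
9 | 2,6-dibromo-3-(2,4-dibromophenoxy)-4-iodophenol | Oc1c(Br)cc(I)c(Oc2ccc(Br)cc2Br)c1Br | intermediate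
10 | 1,3-dibromo-4-(2,4-dibromophenoxy)-5-iodo-2-methoxybenzene | COc1c(Br)cc(I)c(Oc2ccc(Br)cc2Br)c1Br | intermediate
11 | [3,5-dibromo-2-(2,4-dibromophenoxy)-4-methoxyphenyl]magnesium chloride | COc1c(Br)cc([Mg]Cl)c(Oc2ccc(Br)cc2Br)c1Br | intermediate
12 | dimethyl [3,5-dibromo-2-(2,4-dibromophenoxy)-4-methoxyphenyl]boronate | COB(OC)c1cc(Br)c(OC)c(Br)c1Oc1ccc(Br)cc1Br | intermediate
13 | 3,5-dibromo-2-(2,4-dibromophenoxy)-4-methoxyphenol | COc1c(Br)cc(O)c(Oc2ccc(Br)cc2Br)c1Br | target

**Total step count:** 6
**Longest linear sequence:** 6 steps, from cyclohexane-1,3-dione 1 to 13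

**Steps most likely to fail**

1. Step 3. Bromination may stray to the gamma methylene C4, or the alpha-bromo ketone may lose HBr before the third bromine has arrived, so that the phenol formed early is brominated para to its hydroxyl; HBr may also cleave the aryl vinyl ether. The fallback sets out from 4 and comes back at 8; it makes the arene first and lets the phenol hydroxyl deliver the bromines. Kinetic deprotonation of 4 with LiN(SiMe3)2 in THF at −78 °C and trapping with PhSeCl should give racemic 3-(2,4-dibromophenoxy)-6-(phenylselanyl)cyclohex-2-en-1-one F1. Oxidation with H2O2 and pyridine in CH2Cl2, selenoxide syn elimination and tautomerisation should give 3-(2,4-dibromophenoxy)phenol F2. Br2 (2 equiv) with tert-butylamine in toluene at −70 °C, the amine-mediated ortho bromination of phenols, should then brominate both carbons ortho to the hydroxyl and give 8.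

2. Step 6. Exchange may lose chemoselectivity and attack the bromides ortho to oxygen, or the aryl Grignard may be protonated before borylation, which amounts to net deiodination. The fallback sets out from 8 and comes back at 13; it oxidises the arene instead of using an organometallic. Teuber oxidation of 8 with (KSO3)2NO and KH2PO4 in acetone–water should give 2,6-dibromo-3-(2,4-dibromophenoxy)cyclohexa-2,5-diene-1,4-dione F3. Na2S2O4 in EtOAc–water should reduce it to 2,6-dibromo-3-(2,4-dibromophenoxy)benzene-1,4-diol F4. MeI with one equivalent of KHCO3 in DMF under argon should methylate the more acidic hydroxyl, the one flanked by two bromines, and give 13; this selectivity rests only on the acidity difference between the two hydroxyls.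

3. Step 4. Iodination of the electron-poor phenol may stall, or oxidative coupling of the phenol may compete. The fallback sets out from 8 and comes back at 13; it brings in the C4 oxygen directly and already differentiated. Elbs persulfate oxidation of 8 with K2S2O8 in aqueous NaOH–pyridine at 0 °C to rt should give potassium 3,5-dibromo-2-(2,4-dibromophenoxy)-4-hydroxyphenyl sulfate F5, in which the new para oxygen is masked as the sulfate and the original hydroxyl is free. Me2SO4 with NaOH should methylate that free hydroxyl to potassium 3,5-dibromo-2-(2,4-dibromophenoxy)-4-methoxyphenyl sulfate F6. Hot aqueous HCl should hydrolyse the aryl sulfate to 13.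

**Further compounds**
F1 | step 3 | 3-(2,4-dibromophenoxy)-6-(phenylselanyl)cyclohex-2-en-1-one (racemic) | O=C1C=C(Oc2ccc(Br)cc2Br)CCC1[Se]c1ccccc1
F2 | step 3 | 3-(2,4-dibromophenoxy)phenol | Oc1cccc(Oc2ccc(Br)cc2Br)c1
F3 | step 6 | 2,6-dibromo-3-(2,4-dibromophenoxy)cyclohexa-2,5-diene-1,4-dione | O=C1C=C(Br)C(=O)C(Br)=C1Oc1ccc(Br)cc1Br
F4 | step 6 | 2,6-dibromo-3-(2,4-dibromophenoxy)benzene-1,4-diol | Oc1cc(Br)c(O)c(Br)c1Oc1ccc(Br)cc1Br
F5 | step 4 | potassium 3,5-dibromo-2-(2,4-dibromophenoxy)-4-hydroxyphenyl sulfate | [K+].[O-]S(=O)(=O)Oc1cc(Br)c(O)c(Br)c1Oc1ccc(Br)cc1Br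
F6 | step 4 | potassium 3,5-dibromo-2-(2,4-dibromophenoxy)-4-methoxyphenyl sulfate | [K+].[O-]S(=O)(=O)Oc1cc(Br)c(OC)c(Br)c1Oc1ccc(Br)cc1Br
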